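**Retrosynthetic overview**
1. Target 10 ⇐ O–O reduction and desilylation of bicyclic endoperoxide 8, itself the [4+2] adduct of singlet oxygen and cis-dioxygenated cyclohexa-1,5-diene 7. This places the C3 and C6 hydroxyls cis to each other and anti to the C4/C5 oxygens.
2. Diene 7 ⇐ epoxide-to-allylic-silyl-ether isomerisation of epoxy dibenzoate 5, which fixes the benzoate on target C5 and a masked free hydroxyl on C4.
3. 5 ⇐ ester reduction and double benzoylation of shikimate 4,5-epoxide 3 ⇐ Mitsunobu closure of methyl shikimate 2 ⇐ (−)-shikimic acid 1, which supplies the carbocycle and the C4/C5 stereocentres.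
4. Ring order: cyclohexene bought; oxirane formed in step 2 and opened in step 5; 2,3-dioxabicyclo[2.2.2]octene formed in step 6 and cleaved in the same flask.

Assumption: natural (−)-shikimic acid (3R,4S,5R) is the purchased chiral material. Locants in intermediate names count from the ring carbon carrying the one-carbon substituent (C1), so shikimate C2/C3/C4/C5 become target C6/C5/C4/C3.

**Route**

Step 1
Reactants: 1 (−)-shikimic acid
Product: 2 methyl (3R,4S,5R)-3,4,5-trihydroxycyclohex-1-ene-1-carboxylate (methyl shikimate)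
Conditions: MeOH, CSA (cat.), reflux
Reagents that add atoms: methanol, CO
Why: Fischer esterification of the conjugated acid; no stereocentre is touched.

Step 2
Reactants: 2 methyl shikimate
Product: 3 methyl (3R,4R,5S)-4,5-epoxy-3-hydroxycyclohex-1-ene-1-carboxylate (oxirane cis to the 3-OH)
Conditions: PPh3, DIAD, THF, 0 °C → rt
Reagents that add atoms: none
Why: Intramolecular Mitsunobu etherification in which the less hindered C5-OH is activated and displaced by the trans-vicinal C4 oxygen with inversion at C5, so C3 and C4 keep their purchased configuration.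

Step 3
Reactants: 3 methyl (3R,4R,5S)-4,5-epoxy-3-hydroxycyclohex-1-ene-1-carboxylate
Product: 4 [(3R,4R,5S)-4,5-epoxy-3-hydroxycyclohex-1-en-1-yl]methanol
Conditions: DIBAL-H (3.3 equiv), CH2Cl2, −78 °C; Rochelle salt work-up
Reagents that add atoms: none
Why: 1,2-Reduction of the enoate to the allylic alcohol by DIBAL-H is much faster at −78 °C than hydride opening of the non-allylic oxirane; no stereocentre is changed.

Step 4
Reactants: 4 [(3R,4R,5S)-4,5-epoxy-3-hydroxycyclohex-1-en-1-yl]methanol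
Product: 5 [(3R,4S,5S)-3-(benzoyloxy)-4,5-epoxycyclohex-1-en-1-yl]methyl benzoate
Conditions: Bz2O (2.5 equiv), Et3N, DMAP (cat.), CH2Cl2, 0 °C → rt
Reagents that add atoms: benzoic anhydride, O=C(OC(=O)c1ccccc1)c1ccccc1
Why: DMAP-catalysed acylation puts both benzoates of the target in place at once (primary carbinol and the future C5 oxygen), and the halide-free conditions leave the oxirane intact.

Step 5
Reactants: 5 [(3R,4S,5S)-3-(benzoyloxy)-4,5-epoxycyclohex-1-en-1-yl]methyl benzoate
Product: 7 [(3R,4S)-3-(benzoyloxy)-4-(trimethylsilyloxy)cyclohexa-1,5-dien-1-yl]methyl benzoate, via trans-silyloxy triflate 6 (not isolated)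
Conditions: TMSOTf, 2,6-lutidine, toluene, −78 °C; then DBU, −78 °C → rt; filter through Et3N-deactivated silica, use at once
Reagents that add atoms: trimethylsilyl trifluoromethanesulfonate, C[Si](C)(C)OS(=O)(=O)C(F)(F)F
Why: Noyori-type epoxide-to-allylic-silyl-ether isomerisation, in which the silylated oxirane opens trans-diaxially at C5 (remote from the benzoate, which being cis cannot participate) and DBU removes the anti-periplanar allylic H6 in an E2 step; the C4–O bond is never broken, so C4 is retained.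

Step 6
Reactants: 7 [(3R,4S)-3-(benzoyloxy)-4-(trimethylsilyloxy)cyclohexa-1,5-dien-1-yl]methyl benzoate
Product: 10 [(3R,4S,5R,6S)-5-(benzoyloxy)-3,4,6-trihydroxycyclohex-1-en-1-yl]methyl benzoate (target), via endoperoxide 8 (not isolated), via TMS-protected enediol 9 (not isolated)
Conditions: O2, TPP (cat.), hν (visible), CH2Cl2, −20 °C; then thiourea, MeOH–H2O, 0 °C → rt; then citric acid (cat.), MeOH, rt
Reagents that add atoms: dioxygen (as singlet oxygen), O=O
Why: [4+2] cycloaddition of singlet oxygen to the s-cis ring diene occurs on the face anti to the cis C3-OBz/C4-OTMS pair, setting both new C–O stereocentres cis to each other and trans to the purchased ones; thiourea then cleaves the O–O bond with retention and mild acid methanolysis removes the TMS group without benzoate migration.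

**Compound list**
1 | (−)-shikimic acid, (3R,4S,5R)-3,4,5-trihydroxycyclohex-1-ene-1-carboxylic acid | O=C(O)C1=C[C@@H](O)[C@@H](O)[C@H](O)C1 | starting material
2 | methyl (3R,4S,5R)-3,4,5-trihydroxycyclohex-1-ene-1-carboxylate | COC(=O)C1=C[C@@H](O)[C@@H](O)[C@H](O)C1 | intermediate
3 | methyl (3R,4R,5S)-4,5-epoxy-3-hydroxycyclohex-1-ene-1-carboxylate (oxirane cis to 3-OH) | COC(=O)C1=C[C@@H](O)[C@H]2O[C@H]2C1 | intermediate
4 | [(3R,4R,5S)-4,5-epoxy-3-hydroxycyclohex-1-en-1-yl]methanol | OCC1=C[C@@H](O)[C@H]2O[C@H]2C1 | intermediate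
5 | [(3R,4S,5S)-3-(benzoyloxy)-4,5-epoxycyclohex-1-en-1-yl]methyl benzoate | O=C(OCC1=C[C@@H](OC(=O)c2ccccc2)[C@H]3O[C@H]3C1)c1ccccc1 | intermediate
6 | [(3R,4R,5R)-3-(benzoyloxy)-5-(trifluoromethanesulfonyloxy)-4-(trimethylsilyloxy)cyclohex-1-en-1-yl]methyl benzoate (3,4-cis, 4,5-trans) | O=C(OCC1=C[C@@H](OC(=O)c2ccccc2)[C@@H](O[Si](C)(C)C)[C@H](OS(=O)(=O)C(F)(F)F)C1)c1ccccc1 | intermediate (not isolated)
7 | [(3R,4S)-3-(benzoyloxy)-4-(trimethylsilyloxy)cyclohexa-1,5-dien-1-yl]methyl benzoate (cis) | O=C(OCC1=C[C@@H](OC(=O)c2ccccc2)[C@@H](O[Si](C)(C)C)C=C1)c1ccccc1 | intermediate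
8 | [(1R,4S,7R,8R)-8-(benzoyloxy)-7-(trimethylsilyloxy)-2,3-dioxabicyclo[2.2.2]oct-5-en-5-yl]methyl benzoate (peroxide bridge anti to both oxygen substituents) | O=C(OCC1=C[C@@H]2[C@H](O[Si](C)(C)C)[C@H](OC(=O)c3ccccc3)[C@H]1OO2)c1ccccc1 | intermediate (not isolated)
9 | [(3R,4S,5R,6S)-5-(benzoyloxy)-3,6-dihydroxy-4-(trimethylsilyloxy)cyclohex-1-en-1-yl]methyl benzoate | O=C(OCC1=C[C@@H](O)[C@H](O[Si](C)(C)C)[C@H](OC(=O)c2ccccc2)[C@H]1O)c1ccccc1 | intermediate (not isolated)
10 | [(3R,4S,5R,6S)-5-(benzoyloxy)-3,4,6-trihydroxycyclohex-1-en-1-yl]methyl benzoate | O=C(OCC1=C[C@@H](O)[C@H](O)[C@H](OC(=O)c2ccccc2)[C@H]1O)c1ccccc1 | target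

**Totals**
Total step count: 6. Longest linear sequence: 6 (fully linear from 1).

**Steps most likely to fail**

Step 5 (epoxide to silyloxy diene). The risks are loss of benzoic acid from 7 under DBU to give an arene, and ionisation of the allylic benzoate by the silyl triflate. The fallback replaces the Lewis acid/amidine E2 by a selenium redox sequence; it sets out from 5 and comes back at 7. The oxirane of 5 is opened trans-diaxially at C5 with PhSeNa ((PhSe)2, NaBH4, EtOH–THF, 0 °C) to give [(3R,4R,5R)-3-(benzoyloxy)-4-hydroxy-5-(phenylselanyl)cyclohex-1-en-1-yl]methyl benzoate F1. Its C4 hydroxyl is capped at once (TMSCl, imidazole, CH2Cl2, 0 °C), before the neighbouring benzoate can migrate, to give the silyl ether [(3R,4R,5R)-3-(benzoyloxy)-5-(phenylselanyl)-4-(trimethylsilyloxy)cyclohex-1-en-1-yl]methyl benzoate F2. Oxidation with mCPBA (CH2Cl2, −78 °C) gives the selenoxide of F2 F3, which on warming with i-Pr2NH undergoes syn-elimination away from the oxygenated carbon, toward C6, and delivers 7.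

Step 6 (photooxygenation, reduction, desilylation in one flask). The risks are erosion of facial selectivity if the small, labile TMS group is lost during irradiation (a free hydroxyl steers singlet oxygen to the wrong face), and difficulty in purifying a one-pot product. The fallback changes the protecting group and isolates each stage; it sets out from 7 and comes back at 10. Methanolysis of 7 (citric acid, MeOH, 0 °C) gives the dienol [(3R,4S)-3-(benzoyloxy)-4-hydroxycyclohexa-1,5-dien-1-yl]methyl benzoate F4. Resilylation (TBSOTf, 2,6-lutidine, CH2Cl2, −78 °C) gives the bulky, robust ether [(3R,4S)-3-(benzoyloxy)-4-(tert-butyldimethylsilyloxy)cyclohexa-1,5-dien-1-yl]methyl benzoate F5. Photooxygenation (O2, TPP, hν, CH2Cl2, −20 °C) gives the endoperoxide [(1R,4S,7R,8R)-8-(benzoyloxy)-7-(tert-butyldimethylsilyloxy)-2,3-dioxabicyclo[2.2.2]oct-5-en-5-yl]methyl benzoate F6, which is isolated and checked for facial purity. Separate reduction with thiourea in MeOH gives the diol [(3R,4S,5R,6S)-5-(benzoyloxy)-4-(tert-butyldimethylsilyloxy)-3,6-dihydroxycyclohex-1-en-1-yl]methyl benzoate F7, and HF·pyridine (THF, 0 °C) then gives 10.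

Step 3 (DIBAL-H reduction beside a free hydroxyl and an oxirane). The risks are hydride delivery to the oxirane from the neighbouring aluminium alkoxide and loss of the very polar diol on work-up. The fallback is a protect–reduce–release detour; it sets out from 3 and comes back at 4. Silylation of 3 (TESCl, imidazole, DMF, 0 °C) gives methyl (3R,4S,5S)-4,5-epoxy-3-(triethylsilyloxy)cyclohex-1-ene-1-carboxylate F8. Reduction with DIBAL-H (2.2 equiv, CH2Cl2, −78 °C) gives the lipophilic alcohol [(3R,4S,5S)-4,5-epoxy-3-(triethylsilyloxy)cyclohex-1-en-1-yl]methanol F9. Buffered fluoride (TBAF, AcOH, THF, 0 °C) then releases 4.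

**Further compounds**
F1 | step 5 | [(3R,4R,5R)-3-(benzoyloxy)-4-hydroxy-5-(phenylselanyl)cyclohex-1-en-1-yl]methyl benzoate | O=C(OCC1=C[C@@H](OC(=O)c2ccccc2)[C@@H](O)[C@H]([Se]c3ccccc3)C1)c1ccccc1
F2 | step 5 | [(3R,4R,5R)-3-(benzoyloxy)-5-(phenylselanyl)-4-(trimethylsilyloxy)cyclohex-1-en-1-yl]methyl benzoate | O=C(OCC1=C[C@@H](OC(=O)c2ccccc2)[C@@H](O[Si](C)(C)C)[C@H]([Se]c3ccccc3)C1)c1ccccc1
F3 | step 5 | selenoxide of F2 (mixture at selenium) | O=C(OCC1=C[C@@H](OC(=O)c2ccccc2)[C@@H](O[Si](C)(C)C)[C@H]([Se](=O)c3ccccc3)C1)c1ccccc1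
F4 | step 6 | [(3R,4S)-3-(benzoyloxy)-4-hydroxycyclohexa-1,5-dien-1-yl]methyl benzoate | O=C(OCC1=C[C@@H](OC(=O)c2ccccc2)[C@@H](O)C=C1)c1ccccc1
F5 | step 6 | [(3R,4S)-3-(benzoyloxy)-4-(tert-butyldimethylsilyloxy)cyclohexa-1,5-dien-1-yl]methyl benzoate | O=C(OCC1=C[C@@H](OC(=O)c2ccccc2)[C@@H](O[Si](C)(C)C(C)(C)C)C=C1)c1ccccc1
F6 | step 6 | [(1R,4S,7R,8R)-8-(benzoyloxy)-7-(tert-butyldimethylsilyloxy)-2,3-dioxabicyclo[2.2.2]oct-5-en-5-yl]methyl benzoate | O=C(OCC1=C[C@@H]2[C@H](O[Si](C)(C)C(C)(C)C)[C@H](OC(=O)c3ccccc3)[C@H]1OO2)c1ccccc1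
F7 | step 6 | [(3R,4S,5R,6S)-5-(benzoyloxy)-4-(tert-butyldimethylsilyloxy)-3,6-dihydroxycyclohex-1-en-1-yl]methyl benzoate | O=C(OCC1=C[C@@H](O)[C@H](O[Si](C)(C)C(C)(C)C)[C@H](OC(=O)c2ccccc2)[C@H]1O)c1ccccc1
F8 | step 3 | methyl (3R,4S,5S)-4,5-epoxy-3-(triethylsilyloxy)cyclohex-1-ene-1-carboxylate | COC(=O)C1=C[C@@H](O[Si](CC)(CC)CC)[C@H]2O[C@H]2C1
F9 | step 3 | [(3R,4S,5S)-4,5-epoxy-3-(triethylsilyloxy)cyclohex-1-en-1-yl]methanol | OCC1=C[C@@H](O[Si](CC)(CC)CC)[C@H]2O[C@H]2C1
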